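The labdane half is cut through ring B at C8–C9 and C5–C10 (labdane numbering), so that rings A and B arise together from an acyclic ester. In the key step a C5 radical, released from a thionocarbonate, closes ring A onto C10 of an (E)-enal, and the resulting C9 radical closes ring B onto a terminal alkyne that becomes the 8(17)-methylidene. The step exploits the exocyclic C8=C17 alkene as the trace of an alkyne and C11 as a formyl handle on C9. The C4 ester stereocentre steers the cascade and is methylated afterwards; a B-alkyl Suzuki coupling then joins an eudesmanyl ether made from β-eudesmol.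

Key step: step 10

Remark: labdane numbering is used for the diterpenoid half and eudesmane numbering for the sesquiterpenoid half; commercial (+)-β-eudesmol is assumed to carry the eudesmane configuration drawn for the target.

Step 1
Reactants: 1 geraniol
Product: 2 geranyl tert-butyldimethylsilyl ether
Conditions: TBSCl, imidazole, CH2Cl2, rt
Reagents that add atoms: tert-butyldimethylsilyl chloride, CC(C)(C)[Si](C)(C)Cl
Why: Standard silylation of the primary allylic alcohol, which creates no stereocentre and leaves untouched the E-alkene that later becomes the C9=C10 acceptor.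

Step 2
Reactants: 2 geranyl tert-butyldimethylsilyl ether
Product: 4 (4E)-6-[(tert-butyldimethylsilyl)oxy]-4-methylhex-4-en-1-ol, via aldehyde 3 (not isolated)
Conditions: O3 (1.0 equiv), pyridine, CH2Cl2/MeOH, −78 °C; then NaBH4, −78 to 0 °C
Reagents that add atoms: ozone, [O-][O+]=O
Why: Chemoselective ozonolysis should cleave the remote, more electron-rich alkene rather than the one deactivated by the allylic silyloxy group, and the borohydride work-up reduces the aldehyde directly to the primary alcohol.

Step 3
Reactants: 4 (4E)-6-[(tert-butyldimethylsilyl)oxy]-4-methylhex-4-en-1-ol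
Product: 5 tert-butyl{[(2E)-6-iodo-3-methylhex-2-en-1-yl]oxy}dimethylsilane
Conditions: I2, PPh3, imidazole, CH2Cl2, 0 °C
Reagents that add atoms: iodine, II
Why: Appel-type iodination of the unhindered primary alcohol by SN2 displacement, with no stereocentre involved.

Step 4
Reactants: 6 methyl acetoacetate; 7 3-bromo-1-(trimethylsilyl)prop-1-yne
Product: 9 methyl 3-oxo-7-(trimethylsilyl)hept-6-ynoate, via dianion 8 (not isolated)
Conditions: NaH, THF, 0 °C; n-BuLi, 0 °C; then 7, 0 °C; aq. NH4Cl
Reagents that add atoms: none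
Why: Weiler dianion alkylation, in which the more reactive terminal carbanion of the acetoacetate dianion displaces the propargylic bromide and so attaches the carbons that become C7, C8 and C17.

Step 5
Reactants: 9 methyl 3-oxo-7-(trimethylsilyl)hept-6-ynoate
Product: 10 methyl (3R)-3-hydroxy-7-(trimethylsilyl)hept-6-ynoate
Conditions: RuCl2[(R)-BINAP] (0.5 mol%), H2 (4 atm), MeOH, 50 °C
Reagents that add atoms: none
Why: Noyori asymmetric hydrogenation of a β-keto ester, where the (R)-BINAP ligand should give the (R)-carbinol as it does for methyl acetoacetate, and the silyl-capped internal alkyne is expected to survive at this low pressure.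

Step 6
Reactants: 10 methyl (3R)-3-hydroxy-7-(trimethylsilyl)hept-6-ynoate; 5 tert-butyl{[(2E)-6-iodo-3-methylhex-2-en-1-yl]oxy}dimethylsilane
Product: 12 methyl (2R,3R)-2-[(4E)-6-[(tert-butyldimethylsilyl)oxy]-4-methylhex-4-en-1-yl]-3-hydroxy-7-(trimethylsilyl)hept-6-ynoate, via dianion 11 (not isolated)
Conditions: LiN(iPr)2 (2.2 equiv), THF, −78 to −20 °C; then 5, HMPA, −78 to 0 °C; aq. NH4Cl
Reagents that add atoms: none
Why: Fráter–Seebach alkylation, in which the chelated dilithium alkoxide-enolate is alkylated by the primary iodide on the face anti to the carbinol substituent, setting the C4 stereocentre (2R) with 2,3-anti configuration.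

Step 7
Reactants: 12 methyl (2R,3R)-2-[(4E)-6-[(tert-butyldimethylsilyl)oxy]-4-methylhex-4-en-1-yl]-3-hydroxy-7-(trimethylsilyl)hept-6-ynoate
Product: 13 methyl (2R,3R)-3-hydroxy-2-[(4E)-6-hydroxy-4-methylhex-4-en-1-yl]hept-6-ynoate
Conditions: TBAF (2.5 equiv), THF, 0 °C to rt
Reagents that add atoms: none
Why: Fluoride should cleave the primary silyl ether and the alkynyl C–Si bond in one operation, exposing the allylic alcohol and the terminal alkyne without touching the stereocentres.

Step 8
Reactants: 13 methyl (2R,3R)-3-hydroxy-2-[(4E)-6-hydroxy-4-methylhex-4-en-1-yl]hept-6-ynoate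
Product: 14 methyl (2R,3R)-3-hydroxy-2-[(4E)-4-methyl-6-oxohex-4-en-1-yl]hept-6-ynoate
Conditions: MnO2 (activated, excess), CH2Cl2, rt
Reagents that add atoms: none
Why: Activated MnO2 oxidises only the allylic alcohol, so the (E)-enal should form with the secondary alcohol and the alkene geometry intact.

Step 9
Reactants: 14 methyl (2R,3R)-3-hydroxy-2-[(4E)-4-methyl-6-oxohex-4-en-1-yl]hept-6-ynoate
Product: 15 methyl (2R,3R)-2-[(4E)-4-methyl-6-oxohex-4-en-1-yl]-3-[(phenoxycarbonothioyl)oxy]hept-6-ynoate
Conditions: PhOC(S)Cl, pyridine, DMAP (cat.), CH2Cl2, 0 °C to rt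
Reagents that add atoms: O-phenyl chlorothionoformate, S=C(Cl)Oc1ccccc1
Why: Acylation of the secondary alcohol to the aryl thionocarbonate installs the radical leaving group at C5 under weakly basic conditions that should not eliminate the β-oxy ester.

Step 10
Reactants: 15 methyl (2R,3R)-2-[(4E)-4-methyl-6-oxohex-4-en-1-yl]-3-[(phenoxycarbonothioyl)oxy]hept-6-ynoate
Product: 19 methyl 9β-formyl-10β-methyl-8(17)-methylidene-trans-decalin-4α-carboxylate (labdane numbering; 4β-H, 5α-H, 9α-H), via C5 radical 16 (not isolated), via C9 radical 17 (not isolated), via vinyl radical 18 (not isolated)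
Conditions: Bu3SnH (1.3 equiv) and AIBN (0.2 equiv) by syringe pump over 10 h, toluene (0.005 M), 110 °C
Reagents that add atoms: none
Why: Bu3Sn• adds to the thiocarbonyl sulfur and β-scission releases the secondary C5 radical, which closes ring A by 6-exo-trig addition to C10, the β-carbon of the (E)-enal; the formyl-stabilised C9 radical then closes ring B by 6-exo-dig addition to C8 of the alkyne, and the vinyl radical takes hydrogen from Bu3SnH to leave the 8(17)-methylidene. The closest known reaction type is a Barton–McCombie-initiated tin hydride tandem radical cyclisation onto an activated alkene and an alkyne. Ring A should form through a chair transition state in which the C4 ester and the C5 butynyl chain are equatorial and C9 is pseudo-equatorial with C20 axial, so the C4 stereocentre set in step 6 fixes C5 (α-H) and C10 (β-methyl). Ring B should then form through a chair in which the planar C9 radical attacks the alkyne held equatorially at C5, giving the trans-decalin with the formyl group equatorial (9β). The step needs cyclisation to beat hydrogen transfer to the C5 and C9 radicals and stannyl addition to the alkyne, which the syringe-pump addition (low standing Bu3SnH concentration), the activated enal and the pre-organised trans-1,2-disubstituted cyclohexane should secure.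

Step 11
Reactants: 19 methyl 9β-formyl-10β-methyl-8(17)-methylidene-trans-decalin-4α-carboxylate
Product: 20 methyl 9β-ethenyl-10β-methyl-8(17)-methylidene-trans-decalin-4α-carboxylate (labdane numbering; 4β-H, 5α-H, 9α-H)
Conditions: Zn, CH2Br2, TiCl4, THF/CH2Cl2, 0 °C to rt
Reagents that add atoms: dibromomethane, BrCBr
Why: Lombardo–Takai methylenation with the non-basic Zn/CH2Br2/TiCl4 reagent should convert the aldehyde into the vinyl group without epimerising C9, without moving the 8(17)-alkene into conjugation and without touching the ester.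

Step 12
Reactants: 20 methyl 9β-ethenyl-10β-methyl-8(17)-methylidene-trans-decalin-4α-carboxylate
Product: 22 methyl 13,14,15,16-tetranorlabda-8(17),11-dien-19-oate (4α-CH3, 4β-CO2CH3, 5α-H, 9α-H, 10β-CH3), via enolate 21 (not isolated)
Conditions: LiN(iPr)2, THF/HMPA, −78 to −30 °C; then MeI, −78 to 0 °C
Reagents that add atoms: iodomethane, CI
Why: Ester enolate alkylation, in which iodomethane should approach C4 from the equatorial α face, away from the axial C10 methyl on the β face, so the new methyl is 4α and the ester ends axial (4β) as in the target.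

Step 13
Reactants: 23 (+)-β-eudesmol
Product: 24 β-eudesmol 11-O-triethylsilyl ether
Conditions: TESOTf, 2,6-lutidine, CH2Cl2, −78 to 0 °C
Reagents that add atoms: triethylsilyl trifluoromethanesulfonate, CC[Si](CC)(CC)OS(=O)(=O)C(F)(F)F
Why: Silylation of the tertiary side-chain alcohol with the silyl triflate, so that only the oxygen at eudesmane C4 can be alkylated later.

Step 14
Reactants: 24 β-eudesmol 11-O-triethylsilyl ether
Product: 26 11-[(triethylsilyl)oxy]eudesman-4α-ol (11-O-triethylsilyl cryptomeridiol), via organomercurial 25 (not isolated)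
Conditions: Hg(OAc)2, THF/H2O (1:1), rt; then aq. NaOH, NaBH4, 0 °C
Reagents that add atoms: water, O
Why: Oxymercuration–demercuration gives Markovnikov hydration of the exocyclic alkene, and water should attack eudesmane C4 from the α face because the axial β trajectory is blocked by the angular C10 methyl, giving the equatorial 4α-alcohol.

Step 15
Reactants: 26 11-[(triethylsilyl)oxy]eudesman-4α-ol; 27 1-bromobut-2-yne
Product: 29 4α-(but-2-yn-1-yloxy)-11-[(triethylsilyl)oxy]eudesmane, via alkoxide 28 (not isolated)
Conditions: KH, THF, 0 °C; then 27, Bu4NI (cat.), 0 °C to rt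
Reagents that add atoms: none
Why: Williamson etherification, in which the potassium alkoxide of the hindered tertiary alcohol displaces the reactive propargylic bromide by SN2 at a primary carbon, so the configuration at eudesmane C4 is retained.

Step 16
Reactants: 29 4α-(but-2-yn-1-yloxy)-11-[(triethylsilyl)oxy]eudesmane
Product: 31 4α-{[(2E)-3-iodobut-2-en-1-yl]oxy}-11-[(triethylsilyl)oxy]eudesmane, via alkenylzirconocene 30 (not isolated)
Conditions: Cp2Zr(H)Cl (2.2 equiv), THF, rt to 50 °C; then I2, 0 °C
Reagents that add atoms: iodine, II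
Why: Hydrozirconation with Schwartz reagent is a syn addition that, after equilibration with excess reagent, should place zirconium on the methyl-bearing alkyne carbon remote from the bulky ether, and iodinolysis with retention gives the (E)-vinyl iodide.

Step 17
Reactants: 22 methyl 13,14,15,16-tetranorlabda-8(17),11-dien-19-oate; 31 4α-{[(2E)-3-iodobut-2-en-1-yl]oxy}-11-[(triethylsilyl)oxy]eudesmane
Product: 33 methyl 15-{[11-(triethylsilyloxy)eudesman-4α-yl]oxy}labda-8(17),13E-dien-19-oate, via alkylborane 32 (not isolated)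
Conditions: Sia2BH (from BH3·SMe2 and 2-methylbut-2-ene), THF, 0 °C to rt; then 31, Pd(dppf)Cl2 (5 mol%), AsPh3, Cs2CO3, DMF/H2O, rt to 50 °C
Reagents that add atoms: none
Why: The bulky dialkylborane should hydroborate the monosubstituted vinyl group far faster than the 1,1-disubstituted 8(17)-alkene, and the B-alkyl Suzuki–Miyaura coupling with the vinyl iodide proceeds with retention and so fixes the 13E geometry.

Step 18
Reactants: 33 methyl 15-{[11-(triethylsilyloxy)eudesman-4α-yl]oxy}labda-8(17),13E-dien-19-oate
Product: 35 15-[(11-hydroxyeudesman-4α-yl)oxy]labda-8(17),13E-dien-19-oic acid (CNP0156875.1), via carboxylate 34 (not isolated)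
Conditions: NaSPr, DMF, 80 °C; then TBAF, THF, 50 °C; aq. HCl (pH 3)
Reagents that add atoms: none
Why: Thiolate should demethylate the hindered axial ester by SN2 attack at the methyl carbon and fluoride then cleaves the silyl ether, so acidification gives the acid and the tertiary alcohol without touching the ether or the alkenes.

Compound list
1 | geraniol | CC(C)=CCC/C(C)=C/CO | starting material
2 | geranyl tert-butyldimethylsilyl ether | CC(C)=CCC/C(C)=C/CO[Si](C)(C)C(C)(C)C | intermediate
3 | (4E)-6-[(tert-butyldimethylsilyl)oxy]-4-methylhex-4-enal (not isolated) | O=CCC/C(C)=C/CO[Si](C)(C)C(C)(C)C | intermediate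
4 | (4E)-6-[(tert-butyldimethylsilyl)oxy]-4-methylhex-4-en-1-ol | OCCC/C(C)=C/CO[Si](C)(C)C(C)(C)C | intermediate
5 | tert-butyl{[(2E)-6-iodo-3-methylhex-2-en-1-yl]oxy}dimethylsilane | ICCC/C(C)=C/CO[Si](C)(C)C(C)(C)C | intermediate
6 | methyl acetoacetate | COC(=O)CC(C)=O | starting material
7 | 3-bromo-1-(trimethylsilyl)prop-1-yne | C[Si](C)(C)C#CCBr | starting material
8 | sodium lithium dianion of methyl acetoacetate (not isolated) | [Na+].[Li+].C=C([O-])C=C([O-])OC | intermediate
9 | methyl 3-oxo-7-(trimethylsilyl)hept-6-ynoate | COC(=O)CC(=O)CCC#C[Si](C)(C)C | intermediate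
10 | methyl (3R)-3-hydroxy-7-(trimethylsilyl)hept-6-ynoate | COC(=O)C[C@H](O)CCC#C[Si](C)(C)C | intermediate
11 | dilithium alkoxide-enolate of 10 (not isolated) | [Li+].[Li+].COC([O-])=C[C@H]([O-])CCC#C[Si](C)(C)C | intermediate
12 | methyl (2R,3R)-2-[(4E)-6-[(tert-butyldimethylsilyl)oxy]-4-methylhex-4-en-1-yl]-3-hydroxy-7-(trimethylsilyl)hept-6-ynoate | COC(=O)[C@H](CCC/C(C)=C/CO[Si](C)(C)C(C)(C)C)[C@H](O)CCC#C[Si](C)(C)C | intermediate
13 | methyl (2R,3R)-3-hydroxy-2-[(4E)-6-hydroxy-4-methylhex-4-en-1-yl]hept-6-ynoate | COC(=O)[C@H](CCC/C(C)=C/CO)[C@H](O)CCC#C | intermediate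
14 | methyl (2R,3R)-3-hydroxy-2-[(4E)-4-methyl-6-oxohex-4-en-1-yl]hept-6-ynoate | COC(=O)[C@H](CCC/C(C)=C/C=O)[C@H](O)CCC#C | intermediate
15 | methyl (2R,3R)-2-[(4E)-4-methyl-6-oxohex-4-en-1-yl]-3-[(phenoxycarbonothioyl)oxy]hept-6-ynoate | COC(=O)[C@H](CCC/C(C)=C/C=O)[C@H](OC(=S)Oc1ccccc1)CCC#C | intermediate
16 | acyclic secondary C5 radical from 15 (not isolated) | COC(=O)[C@H](CCC/C(C)=C/C=O)[CH]CCC#C | intermediate
17 | ring A cyclohexane carrying the formyl-stabilised C9 radical (not isolated) | C#CCC[C@@H]1[C@](C)(CCC[C@H]1C(=O)OC)[CH]C=O | intermediate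
18 | bicyclic exocyclic vinyl radical at C17 (not isolated) | [CH]=C1CC[C@@H]2[C@](C)(CCC[C@H]2C(=O)OC)[C@H]1C=O | intermediate
19 | methyl 9β-formyl-10β-methyl-8(17)-methylidene-trans-decalin-4α-carboxylate (labdane numbering; 4β-H, 5α-H, 9α-H) | C=C1CC[C@@H]2[C@](C)(CCC[C@H]2C(=O)OC)[C@H]1C=O | intermediate
20 | methyl 9β-ethenyl-10β-methyl-8(17)-methylidene-trans-decalin-4α-carboxylate (labdane numbering; 4β-H, 5α-H, 9α-H) | C=C1CC[C@@H]2[C@](C)(CCC[C@H]2C(=O)OC)[C@H]1C=C | intermediate
21 | lithium ester enolate of 20 (not isolated) | [Li+].C=C1CC[C@@H]2[C@](C)(CCCC2=C([O-])OC)[C@H]1C=C | intermediate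
22 | methyl 13,14,15,16-tetranorlabda-8(17),11-dien-19-oate (4α-CH3, 4β-CO2CH3, 5α-H, 9α-H, 10β-CH3) | C=C1CC[C@@H]2[C@](C)(CCC[C@]2(C)C(=O)OC)[C@H]1C=C | intermediate
23 | (+)-β-eudesmol | C=C1CCC[C@]2(C)CC[C@@H](C(C)(C)O)C[C@H]21 | starting material
24 | β-eudesmol 11-O-triethylsilyl ether | C=C1CCC[C@]2(C)CC[C@@H](C(C)(C)O[Si](CC)(CC)CC)C[C@H]21 | intermediate
25 | 15-(acetoxymercurio)-11-[(triethylsilyl)oxy]eudesman-4α-ol (not isolated) | O[C@]1(C[Hg]OC(C)=O)CCC[C@]2(C)CC[C@@H](C(C)(C)O[Si](CC)(CC)CC)C[C@H]21 | intermediate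
26 | 11-[(triethylsilyl)oxy]eudesman-4α-ol (11-O-triethylsilyl cryptomeridiol) | O[C@]1(C)CCC[C@]2(C)CC[C@@H](C(C)(C)O[Si](CC)(CC)CC)C[C@H]21 | intermediate
27 | 1-bromobut-2-yne | CC#CCBr | starting material
28 | potassium 4α-alkoxide of 26 (not isolated) | [K+].[O-][C@]1(C)CCC[C@]2(C)CC[C@@H](C(C)(C)O[Si](CC)(CC)CC)C[C@H]21 | intermediate
29 | 4α-(but-2-yn-1-yloxy)-11-[(triethylsilyl)oxy]eudesmane | CC#CCO[C@]1(C)CCC[C@]2(C)CC[C@@H](C(C)(C)O[Si](CC)(CC)CC)C[C@H]21 | intermediate
30 | (E)-alkenylzirconocene chloride from 29, zirconium on the methyl-bearing carbon (not isolated) | C/C(=C\CO[C@]1(C)CCC[C@]2(C)CC[C@@H](C(C)(C)O[Si](CC)(CC)CC)C[C@H]21)[Zr](Cl)(C1C=CC=C1)C1C=CC=C1 | intermediate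
31 | 4α-{[(2E)-3-iodobut-2-en-1-yl]oxy}-11-[(triethylsilyl)oxy]eudesmane | C/C(I)=C\CO[C@]1(C)CCC[C@]2(C)CC[C@@H](C(C)(C)O[Si](CC)(CC)CC)C[C@H]21 | intermediate
32 | B-alkyl disiamylborane of 22, boron on C12 (not isolated) | C=C1CC[C@@H]2[C@](C)(CCC[C@]2(C)C(=O)OC)[C@H]1CCB(C(C)C(C)C)C(C)C(C)C | intermediate
33 | methyl 15-{[11-(triethylsilyloxy)eudesman-4α-yl]oxy}labda-8(17),13E-dien-19-oate | C=C1CC[C@@H]2[C@](C)(CCC[C@]2(C)C(=O)OC)[C@H]1CC/C(C)=C/CO[C@]1(C)CCC[C@]2(C)CC[C@@H](C(C)(C)O[Si](CC)(CC)CC)C[C@H]21 | intermediate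
34 | sodium 15-{[11-(triethylsilyloxy)eudesman-4α-yl]oxy}labda-8(17),13E-dien-19-oate (not isolated) | [Na+].C=C1CC[C@@H]2[C@](C)(CCC[C@]2(C)C(=O)[O-])[C@H]1CC/C(C)=C/CO[C@]1(C)CCC[C@]2(C)CC[C@@H](C(C)(C)O[Si](CC)(CC)CC)C[C@H]21 | intermediate
35 | 15-[(11-hydroxyeudesman-4α-yl)oxy]labda-8(17),13E-dien-19-oic acid (CNP0156875.1) | C=C1CC[C@@H]2[C@](C)(CCC[C@]2(C)C(=O)O)[C@H]1CC/C(C)=C/CO[C@]1(C)CCC[C@]2(C)CC[C@@H](C(C)(C)O)C[C@H]21 | target

Total step count: 18
Longest linear sequence: 12 steps (steps 1–3, 6–12, 17 and 18)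

Steps most likely to fail

Step 10. The process at risk is hydrogen transfer from Bu3SnH to the formyl-stabilised C9 radical, or stannyl radical addition to the alkyne, outrunning the slow 6-exo-dig closure, so that the cascade stops after ring A. The fallback separates the two ring closures and closes ring B by polar, gold-catalysed chemistry. Setting out from 15, Bu3SnH/AIBN at ordinary concentration (benzene, 80 °C) should give, by 6-exo cyclisation and reduction, the ring A aldehyde F1. TBSOTf/Et3N (CH2Cl2, 0 °C) should convert it into the silyl enol ether F2. Ph3PAuCl/AgBF4 (5 mol% each) in CH2Cl2/MeOH at rt should then add the enol ether 6-exo-dig to the gold-activated alkyne (Conia-ene type carbocyclisation) and return to the route at 19.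

Step 17. The process at risk is competing hydroboration of the 8(17)-methylidene, or sluggish transfer of the hindered primary alkyl group from boron to palladium. The fallback replaces boron by zirconium and zinc. Setting out from 22, hydrozirconation with Cp2Zr(H)Cl (THF, rt), which discriminates strongly against 1,1-disubstituted alkenes, should give the alkylzirconocene chloride F3. Transmetalation with ZnCl2 should give the alkylzinc chloride F4. Negishi coupling with 31 catalysed by Pd(PPh3)4 (THF, rt to 50 °C) then rejoins the route at 33.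

Step 15. The process at risk is slow O-alkylation of the hindered tertiary alkoxide, so that base-induced isomerisation or elimination of the propargylic bromide takes over. The fallback forms the bond to oxygen at eudesmane C4 from the alkene instead. Setting out from 24 (step 14 is then not needed), Mukaiyama-type hydrogen-atom-transfer hydroalkoxylation (Co(salen) catalyst, N-fluoro-2,4,6-trimethylpyridinium triflate, PhSiH3, excess but-2-yn-1-ol, PhCF3, rt) should add the alcohol to the exocyclic alkene in the Markovnikov sense from the α face and return to the route at 29; no new compound is made on the way.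

Further compounds
F1 | step 10 | ring A aldehyde: methyl (labdane numbering) 5-(but-3-yn-1-yl)-10-methyl-10-(2-oxoethyl)cyclohexane-4-carboxylate, 4α-ester, 5α-H, 10β-methyl | C#CCC[C@@H]1[C@](C)(CCC[C@H]1C(=O)OC)CC=O
F2 | step 10 | tert-butyldimethylsilyl enol ether of F1 | C#CCC[C@@H]1[C@](C)(CCC[C@H]1C(=O)OC)C=CO[Si](C)(C)C(C)(C)C
F3 | step 17 | alkylzirconocene chloride from 22, zirconium on C12 | C=C1CC[C@@H]2[C@](C)(CCC[C@]2(C)C(=O)OC)[C@H]1CC[Zr](Cl)(C3C=CC=C3)C3C=CC=C3
F4 | step 17 | alkylzinc chloride from F3, zinc on C12 | C=C1CC[C@@H]2[C@](C)(CCC[C@]2(C)C(=O)OC)[C@H]1CC[Zn]Cl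
F0 | step 15 | none | none
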